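**Retrosynthetic overview**
1. The strategy rests on C6 of the 1,2-dioxane ring, a fully substituted peroxide carbon (bonded to O1, a methyl group, ring carbon C5 and the C7–C8 tether to the cyclohexenone ring) that lies 1,4 and cis to C3, the ring carbon carrying the propanoate chain.
2. Key disconnection C6–C7: a cyclic tertiary peroxycarbenium ion (fragment A, a 6-methoxy-6-methyl-1,2-dioxane) plus an alkynylboron nucleophile (fragment B); C3 differentiates the two faces of the cation.
3. Fragment A: dioxane closed at O2–C3 by SN2 of a hydroperoxy ketal on a mesylate; C2 and C3 come from an Evans syn aldol of 4-methylpent-4-enal.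
4. Fragment B: purchased 3-ethoxy-2-methylcyclohexenone, methylated twice, Stork–Danheiser alkynylation, enone masked as an allylic silyl ether, alkyne converted to the trifluoroborate.
5. Ring order: cyclohexenone bought; 1,2-dioxane closed within fragment A; the two rings joined at C6–C7; then alkyne saturation, oxidation and esterification.

Key step: step 15

Assumption: 3-ethoxy-2-methylcyclohex-2-en-1-one is treated as a catalogue compound (otherwise one step from 2-methylcyclohexane-1,3-dione, EtOH and TsOH); the ketal carbon of fragment A and the silyloxy carbon of fragment B are carried as mixtures because both centres are erased later.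

**Fragment A**

Step 1
Reactants: 1 4-methylpent-4-en-1-ol
Product: 2 4-methylpent-4-enal
Conditions: (COCl)2, DMSO, CH2Cl2, −78 °C; Et3N, −78 → 0 °C
Reagents that add atoms: none
Why: Swern oxidation converts the primary alcohol to the aldehyde under non-acidic conditions that leave the 1,1-disubstituted alkene alone, and the volatile aldehyde would be used directly as a solution.

Step 2
Reactants: 3 (R)-4-benzyl-3-propionyloxazolidin-2-one; 2 4-methylpent-4-enal
Product: 5 (4R)-4-benzyl-3-[(2R,3S)-3-hydroxy-2,6-dimethylhept-6-enoyl]oxazolidin-2-one, via dibutylboron Z-enolate 4 (not isolated)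
Conditions: Bu2BOTf, iPr2NEt, CH2Cl2, 0 °C; then 2, −78 → 0 °C; pH 7 buffer, MeOH, 30% H2O2, 0 °C
Reagents that add atoms: none
Why: Evans syn aldol, in which the Z-boron enolate reacts through a closed Zimmerman–Traxler chair with one enolate face blocked by the (R)-benzyl auxiliary, which should set C2 as R and the C3 carbinol as S (2,3-syn).

Step 3
Reactants: 5 (4R)-4-benzyl-3-[(2R,3S)-3-hydroxy-2,6-dimethylhept-6-enoyl]oxazolidin-2-one
Product: 6 (2S,3S)-2,6-dimethylhept-6-ene-1,3-diol
Conditions: LiBH4, MeOH (1 equiv), Et2O, 0 °C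
Reagents that add atoms: none
Why: Reductive removal of the auxiliary by hydride attack at the exocyclic imide carbonyl should give the 1,3-diol without touching either stereocentre or the alkene, and the oxazolidinone is recovered.

Step 4
Reactants: 6 (2S,3S)-2,6-dimethylhept-6-ene-1,3-diol
Product: 7 (2S,3S)-1-[(tert-butyldimethylsilyl)oxy]-2,6-dimethylhept-6-en-3-ol
Conditions: TBSCl (1.05 equiv), imidazole, CH2Cl2, 0 °C
Reagents that add atoms: tert-butyldimethylsilyl chloride, CC(C)(C)[Si](C)(C)Cl
Why: Sterically controlled silylation should take the primary hydroxyl and leave the hindered C3 alcohol free for activation.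

Step 5
Reactants: 7 (2S,3S)-1-[(tert-butyldimethylsilyl)oxy]-2,6-dimethylhept-6-en-3-ol
Product: 8 (2S,3S)-1-[(tert-butyldimethylsilyl)oxy]-2,6-dimethylhept-6-en-3-yl methanesulfonate
Conditions: MsCl, Et3N, CH2Cl2, 0 °C
Reagents that add atoms: methanesulfonyl chloride, CS(=O)(=O)Cl
Why: Mesylation through sulfene turns the C3 hydroxyl into a leaving group with retention, ready for the later SN2 inversion.

Step 6
Reactants: 8 (2S,3S)-1-[(tert-butyldimethylsilyl)oxy]-2,6-dimethylhept-6-en-3-yl methanesulfonate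
Product: 10 (2S,3S)-1-[(tert-butyldimethylsilyl)oxy]-6-hydroperoxy-6-methoxy-2-methylheptan-3-yl methanesulfonate (both C6 epimers), via carbonyl oxide 9 (not isolated)
Conditions: O3, CH2Cl2/MeOH, −78 °C; N2 purge, no reductant, concentrate cold
Reagents that add atoms: ozone, [O-][O+]=O; methanol, CO
Why: Ozonolysis with solvent capture (Criegee mechanism): the 1,1-disubstituted alkene cleaves to formaldehyde and the more substituted carbonyl oxide, which methanol traps as the hydroperoxy methyl ketal; the new ketal centre is uncontrolled and is erased in step 15.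

Step 7
Reactants: 10 (2S,3S)-1-[(tert-butyldimethylsilyl)oxy]-6-hydroperoxy-6-methoxy-2-methylheptan-3-yl methanesulfonate (both C6 epimers)
Product: 11 tert-butyl{(2S)-2-[(3R)-6-methoxy-6-methyl-1,2-dioxan-3-yl]propoxy}dimethylsilane (both C6 epimers; fragment A)
Conditions: KOtBu (1.05 equiv), 18-crown-6, THF, 0 °C → rt
Reagents that add atoms: none
Why: Intramolecular peroxide alkylation, in which the weakly basic alpha-effect peroxide anion displaces the mesylate by 6-exo-tet SN2 with inversion, turning the 3S carbinol carbon into the 3R peroxide carbon (2,3-anti as in the target) and closing the 1,2-dioxane.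

**Fragment B**

Step 8
Reactants: 12 3-ethoxy-2-methylcyclohex-2-en-1-one
Product: 14 3-ethoxy-2,6-dimethylcyclohex-2-en-1-one (racemic), via lithium dienolate 13 (not isolated)
Conditions: LDA, THF, −78 °C; MeI, −78 → 0 °C
Reagents that add atoms: iodomethane, CI
Why: Kinetic alpha-prime deprotonation of the vinylogous ester (Stork–Danheiser alkylation) gives the cross-conjugated dienolate, which is C-methylated at C6.

Step 9
Reactants: 14 3-ethoxy-2,6-dimethylcyclohex-2-en-1-one (racemic)
Product: 16 3-ethoxy-2,6,6-trimethylcyclohex-2-en-1-one, via lithium dienolate 15 (not isolated)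
Conditions: LDA, THF, −78 °C; MeI, −78 → rt
Reagents that add atoms: iodomethane, CI
Why: A second kinetic enolisation at the only remaining alpha-prime hydrogen, followed by methylation, installs the gem-dimethyl group.

Step 10
Reactants: 16 3-ethoxy-2,6,6-trimethylcyclohex-2-en-1-one
Product: 18 2,4,4-trimethyl-3-[(trimethylsilyl)ethynyl]cyclohex-2-en-1-one, via tertiary propargylic alcohol 17 (not isolated)
Conditions: TMSC≡CLi (from TMSC≡CH, n-BuLi), CeCl3, THF, −78 → 0 °C; then 2 M HCl, rt
Reagents that add atoms: trimethylsilylacetylene, C#C[Si](C)(C)C; water, O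
Why: Stork–Danheiser sequence, in which the weakly basic alkynylcerium reagent adds 1,2 to the hindered vinylogous ester carbonyl and aqueous acid then ionises the tertiary allylic alcohol and hydrolyses the enol ether, transposing the carbonyl to give the 3-alkynyl enone.

Step 11
Reactants: 18 2,4,4-trimethyl-3-[(trimethylsilyl)ethynyl]cyclohex-2-en-1-one
Product: 19 3-ethynyl-2,4,4-trimethylcyclohex-2-en-1-one
Conditions: K2CO3 (cat.), MeOH, 0 °C, short contact
Reagents that add atoms: none
Why: Carbonate-catalysed methanolysis of the C(sp)–Si bond (protodesilylation) frees the terminal alkyne, with low temperature limiting conjugate addition of methoxide to the ynenone.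

Step 12
Reactants: 19 3-ethynyl-2,4,4-trimethylcyclohex-2-en-1-one
Product: 20 3-ethynyl-2,4,4-trimethylcyclohex-2-en-1-ol (racemic)
Conditions: NaBH4, CeCl3·7H2O, MeOH, 0 °C
Reagents that add atoms: none
Why: Luche reduction delivers hydride 1,2 to the enone carbonyl and so masks the electron-poor enone; the new carbinol centre is racemic and is oxidised away in step 18.

Step 13
Reactants: 20 3-ethynyl-2,4,4-trimethylcyclohex-2-en-1-ol (racemic)
Product: 21 tert-butyl[(3-ethynyl-2,4,4-trimethylcyclohex-2-en-1-yl)oxy]dimethylsilane (racemic)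
Conditions: TBSCl, imidazole, DMF, rt
Reagents that add atoms: tert-butyldimethylsilyl chloride, CC(C)(C)[Si](C)(C)Cl
Why: Standard silylation of the secondary allylic alcohol gives an ether that tolerates the organolithium step and keeps the enyne electron-rich.

Step 14
Reactants: 21 tert-butyl[(3-ethynyl-2,4,4-trimethylcyclohex-2-en-1-yl)oxy]dimethylsilane (racemic)
Product: 24 potassium trifluoro({3-[(tert-butyldimethylsilyl)oxy]-2,6,6-trimethylcyclohex-1-en-1-yl}ethynyl)borate (racemic; fragment B), via lithium acetylide 22 (not isolated), via lithium alkynyltrimethoxyborate 23 (not isolated)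
Conditions: n-BuLi, THF, −78 °C; B(OMe)3, −78 → −20 °C; aq KHF2, → rt
Reagents that add atoms: trimethyl borate, COB(OC)OC; potassium hydrogen difluoride, [K+].[F-].F
Why: Deprotonation of the terminal alkyne, borylation of the acetylide and fluoride exchange is the standard preparation of potassium alkynyltrifluoroborates, which are stable, weighable salts.

**Union and completion**

Step 15
Reactants: 11 tert-butyl{(2S)-2-[(3R)-6-methoxy-6-methyl-1,2-dioxan-3-yl]propoxy}dimethylsilane (both C6 epimers; fragment A); 24 potassium trifluoro({3-[(tert-butyldimethylsilyl)oxy]-2,6,6-trimethylcyclohex-1-en-1-yl}ethynyl)borate (racemic; fragment B)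
Product: 27 (3R,6S)-3-{(2S)-1-[(tert-butyldimethylsilyl)oxy]propan-2-yl}-6-({3-[(tert-butyldimethylsilyl)oxy]-2,6,6-trimethylcyclohex-1-en-1-yl}ethynyl)-6-methyl-1,2-dioxane (mixture only at the ring silyloxy carbon), via alkynyldifluoroborane 25 (not isolated), via peroxycarbenium ion 26 (not isolated)
Conditions: 24 (1.5 equiv), BF3·OEt2 (2.5 equiv), CH2Cl2/MeCN, −78 → −40 °C; aq NaHCO3
Reagents that add atoms: none
Why: Proposed new method: BF3·OEt2 takes fluoride from 24 to give the alkynyldifluoroborane 25 and removes methoxide from either C6 epimer of 11, so both converge on the planar tertiary peroxycarbenium ion 26 (C6=O1+, stabilised by the peroxy oxygen and the methyl group); the boron-bearing alkyne carbon then attacks C6 in an ipso substitution, the positive charge developing at C8 being carried by the electron-rich silyloxy-substituted enyne, and loss of the BF2 unit releases the alkyne. The closest known reaction types are Lewis-acid substitutions of 3-alkoxy-1,2-dioxolanes and 3-alkoxy-1,2-dioxanes by allylsilanes and silyl ketene acetals through peroxycarbenium ions, and BF3-promoted alkynylation of acetal-derived oxocarbenium ions by potassium alkynyltrifluoroborates; the new element is an alkynylboron nucleophile on a peroxycarbenium ion at a fully substituted carbon. No ring is closed: only the C6–C7 bond forms and the 1,2-dioxane made in step 7 is kept. The new stereocentre C6 is controlled by C3, because in the half-chair of 26 the C3 side chain sits pseudoequatorial and attack along the axial trajectory, which leads directly to a chair, should place the alkynyl group axial and cis to the C3 substituent with the methyl group equatorial (6S in 27, which becomes 6R after reduction by a change of CIP priorities only). The step needs 3,6-cis facial selectivity and C–C bond formation faster than O–O heterolysis or loss of the silyl ethers; this is favoured by the slim linear nucleophile, by a syn-axial environment that holds only one hydrogen on C4 and a lone pair on O2, and by the low temperature. Both epimers at the ring silyloxy carbon are carried on, since that centre is oxidised in step 18.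

Step 16
Reactants: 27 (3R,6S)-3-{(2S)-1-[(tert-butyldimethylsilyl)oxy]propan-2-yl}-6-({3-[(tert-butyldimethylsilyl)oxy]-2,6,6-trimethylcyclohex-1-en-1-yl}ethynyl)-6-methyl-1,2-dioxane
Product: 29 (3R,6R)-3-{(2S)-1-[(tert-butyldimethylsilyl)oxy]propan-2-yl}-6-(2-{3-[(tert-butyldimethylsilyl)oxy]-2,6,6-trimethylcyclohex-1-en-1-yl}ethyl)-6-methyl-1,2-dioxane, via Z-alkene 28 (not isolated)
Conditions: KO2CN=NCO2K (excess, in portions), AcOH, pyridine/MeOH, 0 °C → rt
Reagents that add atoms: none
Why: Diimide reduction, a concerted syn transfer of H2 from HN=NH, should saturate the alkyne through the Z-alkene while sparing the O–O bond and the tetrasubstituted ring alkene, which is too hindered for diimide.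

Step 17
Reactants: 29 (3R,6R)-3-{(2S)-1-[(tert-butyldimethylsilyl)oxy]propan-2-yl}-6-(2-{3-[(tert-butyldimethylsilyl)oxy]-2,6,6-trimethylcyclohex-1-en-1-yl}ethyl)-6-methyl-1,2-dioxane
Product: 30 (2S)-2-{(3R,6R)-6-[2-(3-hydroxy-2,6,6-trimethylcyclohex-1-en-1-yl)ethyl]-6-methyl-1,2-dioxan-3-yl}propan-1-ol (mixture at the ring carbinol carbon)
Conditions: HF·pyridine, pyridine, THF, 0 °C → rt
Reagents that add atoms: none
Why: Buffered fluoride desilylation removes both silyl ethers without base, which avoids base-induced fragmentation of the peroxide at the C3–H bond (Kornblum–DeLaMare type).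

Step 18
Reactants: 30 (2S)-2-{(3R,6R)-6-[2-(3-hydroxy-2,6,6-trimethylcyclohex-1-en-1-yl)ethyl]-6-methyl-1,2-dioxan-3-yl}propan-1-ol
Product: 31 (2R)-2-{(3R,6R)-6-methyl-6-[2-(2,6,6-trimethyl-3-oxocyclohex-1-en-1-yl)ethyl]-1,2-dioxan-3-yl}propanoic acid
Conditions: CrO3, H2SO4, acetone, 0 °C
Reagents that add atoms: water, O (second oxygen of the acid, through the aldehyde hydrate)
Why: Jones oxidation takes the primary alcohol through the aldehyde hydrate to the acid and the allylic alcohol to the enone in one operation, so the carbinol mixture converges on one compound, and the dialkyl peroxide is expected to be inert to chromic acid.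

Step 19
Reactants: 31 (2R)-2-{(3R,6R)-6-methyl-6-[2-(2,6,6-trimethyl-3-oxocyclohex-1-en-1-yl)ethyl]-1,2-dioxan-3-yl}propanoic acid
Product: 32 methyl (2R)-2-{(3R,6R)-6-methyl-6-[2-(2,6,6-trimethyl-3-oxocyclohex-1-en-1-yl)ethyl]-1,2-dioxan-3-yl}propanoate (diacarperoxide A)
Conditions: TMSCHN2, PhMe/MeOH, 0 °C
Reagents that add atoms: trimethylsilyldiazomethane, C[Si](C)(C)C=[N+]=[N-]
Why: Esterification by diazomethane generated in situ from trimethylsilyldiazomethane and methanol is neutral, so neither the enolisable C2 centre nor the peroxide meets acid or base.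

**Compound list**
1 | 4-methylpent-4-en-1-ol | CC(=C)CCCO | starting material
2 | 4-methylpent-4-enal | CC(=C)CCC=O | intermediate
3 | (R)-4-benzyl-3-propionyloxazolidin-2-one | O=C1OC[C@@H](Cc2ccccc2)N1C(=O)CC | starting material
4 | dibutylboron Z-enolate of 3 | O=C1OC[C@@H](Cc2ccccc2)N1/C(OB(CCCC)CCCC)=C/C | intermediate
5 | (4R)-4-benzyl-3-[(2R,3S)-3-hydroxy-2,6-dimethylhept-6-enoyl]oxazolidin-2-one | O=C1OC[C@@H](Cc2ccccc2)N1C(=O)[C@H](C)[C@@H](O)CCC(C)=C | intermediate
6 | (2S,3S)-2,6-dimethylhept-6-ene-1,3-diol | OC[C@H](C)[C@@H](O)CCC(C)=C | intermediate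
7 | (2S,3S)-1-[(tert-butyldimethylsilyl)oxy]-2,6-dimethylhept-6-en-3-ol | CC(C)(C)[Si](C)(C)OC[C@H](C)[C@@H](O)CCC(C)=C | intermediate
8 | (2S,3S)-1-[(tert-butyldimethylsilyl)oxy]-2,6-dimethylhept-6-en-3-yl methanesulfonate | CC(C)(C)[Si](C)(C)OC[C@H](C)[C@@H](OS(C)(=O)=O)CCC(C)=C | intermediate
9 | carbonyl oxide from 8 | CC(C)(C)[Si](C)(C)OC[C@H](C)[C@@H](OS(C)(=O)=O)CCC(C)=[O+][O-] | intermediate
10 | (2S,3S)-1-[(tert-butyldimethylsilyl)oxy]-6-hydroperoxy-6-methoxy-2-methylheptan-3-yl methanesulfonate (both C6 epimers) | CC(C)(C)[Si](C)(C)OC[C@H](C)[C@@H](OS(C)(=O)=O)CCC(C)(OC)OO | intermediate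
11 | tert-butyl{(2S)-2-[(3R)-6-methoxy-6-methyl-1,2-dioxan-3-yl]propoxy}dimethylsilane (both C6 epimers; fragment A) | CC(C)(C)[Si](C)(C)OC[C@H](C)[C@H]1CCC(C)(OC)OO1 | intermediate
12 | 3-ethoxy-2-methylcyclohex-2-en-1-one | CCOC1=C(C)C(=O)CCC1 | starting material
13 | lithium dienolate of 12 | CCOC1=C(C)C(O[Li])=CCC1 | intermediate
14 | 3-ethoxy-2,6-dimethylcyclohex-2-en-1-one (racemic) | CCOC1=C(C)C(=O)C(C)CC1 | intermediate
15 | lithium dienolate of 14 | CCOC1=C(C)C(O[Li])=C(C)CC1 | intermediate
16 | 3-ethoxy-2,6,6-trimethylcyclohex-2-en-1-one | CCOC1=C(C)C(=O)C(C)(C)CC1 | intermediate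
17 | 3-ethoxy-2,6,6-trimethyl-1-[(trimethylsilyl)ethynyl]cyclohex-2-en-1-ol (racemic) | CCOC1=C(C)C(O)(C#C[Si](C)(C)C)C(C)(C)CC1 | intermediate
18 | 2,4,4-trimethyl-3-[(trimethylsilyl)ethynyl]cyclohex-2-en-1-one | C[Si](C)(C)C#CC1=C(C)C(=O)CCC1(C)C | intermediate
19 | 3-ethynyl-2,4,4-trimethylcyclohex-2-en-1-one | C#CC1=C(C)C(=O)CCC1(C)C | intermediate
20 | 3-ethynyl-2,4,4-trimethylcyclohex-2-en-1-ol (racemic) | C#CC1=C(C)C(O)CCC1(C)C | intermediate
21 | tert-butyl[(3-ethynyl-2,4,4-trimethylcyclohex-2-en-1-yl)oxy]dimethylsilane (racemic) | C#CC1=C(C)C(O[Si](C)(C)C(C)(C)C)CCC1(C)C | intermediate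
22 | lithium acetylide of 21 | [Li]C#CC1=C(C)C(O[Si](C)(C)C(C)(C)C)CCC1(C)C | intermediate
23 | lithium alkynyltrimethoxyborate from 22 | [Li+].CO[B-](OC)(OC)C#CC1=C(C)C(O[Si](C)(C)C(C)(C)C)CCC1(C)C | intermediate
24 | potassium trifluoro({3-[(tert-butyldimethylsilyl)oxy]-2,6,6-trimethylcyclohex-1-en-1-yl}ethynyl)borate (racemic; fragment B) | [K+].F[B-](F)(F)C#CC1=C(C)C(O[Si](C)(C)C(C)(C)C)CCC1(C)C | intermediate
25 | alkynyldifluoroborane from 24 | FB(F)C#CC1=C(C)C(O[Si](C)(C)C(C)(C)C)CCC1(C)C | intermediate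
26 | peroxycarbenium ion from 11 | CC(C)(C)[Si](C)(C)OC[C@H](C)[C@H]1CCC(C)=[O+]O1 | intermediate
27 | (3R,6S)-3-{(2S)-1-[(tert-butyldimethylsilyl)oxy]propan-2-yl}-6-({3-[(tert-butyldimethylsilyl)oxy]-2,6,6-trimethylcyclohex-1-en-1-yl}ethynyl)-6-methyl-1,2-dioxane | CC(C)(C)[Si](C)(C)OC[C@H](C)[C@H]1CC[C@@](C)(C#CC2=C(C)C(O[Si](C)(C)C(C)(C)C)CCC2(C)C)OO1 | intermediate
28 | Z-alkene from half-reduction of 27 | CC(C)(C)[Si](C)(C)OC[C@H](C)[C@H]1CC[C@@](C)(/C=C\C2=C(C)C(O[Si](C)(C)C(C)(C)C)CCC2(C)C)OO1 | intermediate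
29 | (3R,6R)-3-{(2S)-1-[(tert-butyldimethylsilyl)oxy]propan-2-yl}-6-(2-{3-[(tert-butyldimethylsilyl)oxy]-2,6,6-trimethylcyclohex-1-en-1-yl}ethyl)-6-methyl-1,2-dioxane | CC(C)(C)[Si](C)(C)OC[C@H](C)[C@H]1CC[C@@](C)(CCC2=C(C)C(O[Si](C)(C)C(C)(C)C)CCC2(C)C)OO1 | intermediate
30 | (2S)-2-{(3R,6R)-6-[2-(3-hydroxy-2,6,6-trimethylcyclohex-1-en-1-yl)ethyl]-6-methyl-1,2-dioxan-3-yl}propan-1-ol | OC[C@H](C)[C@H]1CC[C@@](C)(CCC2=C(C)C(O)CCC2(C)C)OO1 | intermediate
31 | (2R)-2-{(3R,6R)-6-methyl-6-[2-(2,6,6-trimethyl-3-oxocyclohex-1-en-1-yl)ethyl]-1,2-dioxan-3-yl}propanoic acid | OC(=O)[C@H](C)[C@H]1CC[C@@](C)(CCC2=C(C)C(=O)CCC2(C)C)OO1 | intermediate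
32 | methyl (2R)-2-{(3R,6R)-6-methyl-6-[2-(2,6,6-trimethyl-3-oxocyclohex-1-en-1-yl)ethyl]-1,2-dioxan-3-yl}propanoate (diacarperoxide A) | COC(=O)[C@H](C)[C@H]1CC[C@@](C)(CCC2=C(C)C(=O)CCC2(C)C)OO1 | target

**Step count**
Total: 19 steps. Longest linear sequence: 12 steps (steps 1–7 then 15–19; the fragment B branch, steps 8–14 then 15–19, is equally long).

**Steps most likely to fail**

1. Step 15 (proposed new method). The alkynylboron species may capture the tertiary peroxycarbenium ion too slowly, so that O–O heterolysis of the cation, attack on the wrong face of C6, or Lewis-acid ionisation of the allylic silyl ether takes over. The fallback uses known chemistry and gives up stereocontrol at C6: the carbon skeleton is assembled first and the tertiary peroxide is made by cobalt-mediated hydroperoxysilylation. It sets out from 8 and 21 and comes back at 29, so step 16 is bypassed as well.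
   - Ozonolysis of 8 in CH2Cl2 at −78 °C with PPh3 work-up would give the methyl ketone (2S,3S)-1-[(tert-butyldimethylsilyl)oxy]-2-methyl-6-oxoheptan-3-yl methanesulfonate F1.
   - Kinetic enolisation of F1 at the methyl group (KHMDS, THF, −78 °C) and trapping with N-(5-chloropyridin-2-yl)bis(trifluoromethanesulfonyl)imide would give the terminal enol triflate (5S,6S)-7-[(tert-butyldimethylsilyl)oxy]-5-[(methanesulfonyl)oxy]-6-methylhept-1-en-2-yl trifluoromethanesulfonate F2.
   - Semi-hydrogenation of 21 (H2, Pd/CaCO3 poisoned with Pb(OAc)2, quinoline) would give tert-butyl[(3-ethenyl-2,4,4-trimethylcyclohex-2-en-1-yl)oxy]dimethylsilane F3.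
   - 9-BBN-H would hydroborate the terminal vinyl group of F3 to the B-alkyl-9-borabicyclo[3.3.1]nonane F4.
   - B-alkyl Suzuki–Miyaura coupling of F4 with F2 (PdCl2(dppf), K3PO4, THF/DMF/H2O, rt) would give the 1,1-disubstituted alkene (2S,3S)-1-[(tert-butyldimethylsilyl)oxy]-8-{3-[(tert-butyldimethylsilyl)oxy]-2,6,6-trimethylcyclohex-1-en-1-yl}-2-methyl-6-methylideneoctan-3-yl methanesulfonate F5, which holds the whole skeleton.
   - Mukaiyama–Isayama hydroperoxysilylation (Co(acac)2, O2, Et3SiH, ClCH2CH2Cl) would place the peroxide on C6 as the triethylsilyl peroxide F6 (both C6 epimers).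
   - K2CO3 in MeOH would free the tertiary hydroperoxide F7, and KOtBu with 18-crown-6 would close the dioxane by SN2 at the mesylate as in step 7.
   - This should give 29 together with its C6 epimer, (3R,6S)-3-{(2S)-1-[(tert-butyldimethylsilyl)oxy]propan-2-yl}-6-(2-{3-[(tert-butyldimethylsilyl)oxy]-2,6,6-trimethylcyclohex-1-en-1-yl}ethyl)-6-methyl-1,2-dioxane F8, to be removed by chromatography. The route is rejoined at 29 (step 17).

2. Step 16. Diimide may stall at the Z-alkene, which is flanked by the quaternary C6 and the fully substituted ring carbon, or may disproportionate before it reacts, leaving incomplete reduction. The fallback sets out from 27 and comes back at 29, replacing hydrogen transfer from diimide by metal-catalysed hydrogenation in two separately controlled stages. H2 over Pd/CaCO3 poisoned with Pb(OAc)2 and quinoline should stop at the Z-alkene 28, which would be isolated. H2 (1 atm) over PtO2 in EtOAc at 0 °C, stopped after one equivalent, should then saturate the disubstituted alkene; the tetrasubstituted ring alkene and the hindered dialkyl peroxide are expected to react much more slowly. This fallback makes no compound outside the list (F0).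

3. Step 18. Under chromic acid the β-peroxy aldehyde intermediate may enolise, causing epimerisation at C2, or the peroxide may degrade in the strong acid. The fallback sets out from 30 and comes back at 31 with two buffered oxidations. Dess–Martin periodinane (NaHCO3, CH2Cl2, 0 °C) would oxidise both alcohols to the keto aldehyde (2R)-2-{(3R,6R)-6-methyl-6-[2-(2,6,6-trimethyl-3-oxocyclohex-1-en-1-yl)ethyl]-1,2-dioxan-3-yl}propanal F9. Pinnick oxidation (NaClO2, NaH2PO4, 2-methylbut-2-ene, t-BuOH/H2O) would then give acid 31.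

**Further compounds**
F1 | step 15 | (2S,3S)-1-[(tert-butyldimethylsilyl)oxy]-2-methyl-6-oxoheptan-3-yl methanesulfonate | CC(C)(C)[Si](C)(C)OC[C@H](C)[C@@H](OS(C)(=O)=O)CCC(C)=O
F2 | step 15 | (5S,6S)-7-[(tert-butyldimethylsilyl)oxy]-5-[(methanesulfonyl)oxy]-6-methylhept-1-en-2-yl trifluoromethanesulfonate | CC(C)(C)[Si](C)(C)OC[C@H](C)[C@@H](OS(C)(=O)=O)CCC(=C)OS(=O)(=O)C(F)(F)F
F3 | step 15 | tert-butyl[(3-ethenyl-2,4,4-trimethylcyclohex-2-en-1-yl)oxy]dimethylsilane (racemic) | C=CC1=C(C)C(O[Si](C)(C)C(C)(C)C)CCC1(C)C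
F4 | step 15 | 9-(2-{3-[(tert-butyldimethylsilyl)oxy]-2,6,6-trimethylcyclohex-1-en-1-yl}ethyl)-9-borabicyclo[3.3.1]nonane | C(CC1=C(C)C(O[Si](C)(C)C(C)(C)C)CCC1(C)C)B1C2CCCC1CCC2
F5 | step 15 | (2S,3S)-1-[(tert-butyldimethylsilyl)oxy]-8-{3-[(tert-butyldimethylsilyl)oxy]-2,6,6-trimethylcyclohex-1-en-1-yl}-2-methyl-6-methylideneoctan-3-yl methanesulfonate | CC(C)(C)[Si](C)(C)OC[C@H](C)[C@@H](OS(C)(=O)=O)CCC(=C)CCC1=C(C)C(O[Si](C)(C)C(C)(C)C)CCC1(C)C
F6 | step 15 | (2S,3S)-1-[(tert-butyldimethylsilyl)oxy]-8-{3-[(tert-butyldimethylsilyl)oxy]-2,6,6-trimethylcyclohex-1-en-1-yl}-2,6-dimethyl-6-[(triethylsilyl)peroxy]octan-3-yl methanesulfonate (both C6 epimers) | CC(C)(C)[Si](C)(C)OC[C@H](C)[C@@H](OS(C)(=O)=O)CCC(C)(OO[Si](CC)(CC)CC)CCC1=C(C)C(O[Si](C)(C)C(C)(C)C)CCC1(C)C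
F7 | step 15 | (2S,3S)-1-[(tert-butyldimethylsilyl)oxy]-8-{3-[(tert-butyldimethylsilyl)oxy]-2,6,6-trimethylcyclohex-1-en-1-yl}-6-hydroperoxy-2,6-dimethyloctan-3-yl methanesulfonate (both C6 epimers) | CC(C)(C)[Si](C)(C)OC[C@H](C)[C@@H](OS(C)(=O)=O)CCC(C)(OO)CCC1=C(C)C(O[Si](C)(C)C(C)(C)C)CCC1(C)C
F8 | step 15 | (3R,6S)-3-{(2S)-1-[(tert-butyldimethylsilyl)oxy]propan-2-yl}-6-(2-{3-[(tert-butyldimethylsilyl)oxy]-2,6,6-trimethylcyclohex-1-en-1-yl}ethyl)-6-methyl-1,2-dioxane (C6 epimer of 29) | CC(C)(C)[Si](C)(C)OC[C@H](C)[C@H]1CC[C@](C)(CCC2=C(C)C(O[Si](C)(C)C(C)(C)C)CCC2(C)C)OO1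
F0 | step 16 | none | none
F9 | step 18 | (2R)-2-{(3R,6R)-6-methyl-6-[2-(2,6,6-trimethyl-3-oxocyclohex-1-en-1-yl)ethyl]-1,2-dioxan-3-yl}propanal | O=C[C@H](C)[C@H]1CC[C@@](C)(CCC2=C(C)C(=O)CCC2(C)C)OO1
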